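The target is methyl shikimate with three different esters on O3, O4 and O5. Everything rests on opening the cyclohexene at its only double bond, the enoate alkene between C1 (the carbon bearing CO2Me) and C2 (the ring CH next to the acetoxy carbon C3): ring-closing metathesis. The precursor is an unprotected acyclic triol carrying a vinyl carbinol at one end and an α-substituted acrylate at the other, assembled from a D-ribose-derived iodide, zinc, indium and methyl 2-(bromomethyl)acrylate. One operation turns it into methyl shikimate with C3, C4 and C5 already set. A cyclic orthoacetate on the cis O3/O4 diol then protects during O5 acylation and later delivers the 3-acetate.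

Key step: step 3

Assumption: (R)-2-methylbutanoic acid is bought as the single enantiomer; ring compounds are numbered as in shikimic acid (C1 bears CO2Me, C2 is the alkene CH, C3 to C5 bear oxygen, C6 is CH2).

Step 1
Reactants: 1 methyl β-D-ribofuranoside
Product: 2 methyl 5-deoxy-5-iodo-β-D-ribofuranoside
Conditions: I2, PPh3, imidazole, THF, 65 °C
Reagents that add atoms: iodine, II
Why: Garegg–Samuelsson (Appel-type) iodination, in which the alkoxyphosphonium ion forms fastest at the primary C5 hydroxyl and is displaced by iodide in an SN2 step, so the secondary hydroxyls and all stereocentres should stay untouched.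

Step 2
Reactants: 2 methyl 5-deoxy-5-iodo-β-D-ribofuranoside; 3 methyl 2-(bromomethyl)acrylate
Product: 5 methyl (4R,5S,6R)-4,5,6-trihydroxy-2-methylideneoct-7-enoate, via dihydroxypentenal 4 (not isolated)
Conditions: Zn dust, THF/H2O 4:1, ultrasound, 40 °C; filter; then In powder, 3, rt
Reagents that add atoms: none
Why: Bernet–Vasella reductive fragmentation (zinc insertion into the C–I bond, β-elimination of the ring oxygen, loss of methoxide) should unveil enal 4, and the indium-mediated Barbier allylation in water then adds the 2-(methoxycarbonyl)allyl group under α-chelation control by the free C2 hydroxyl of 4, which sets the new carbinol centre threo to that hydroxyl, i.e. as 4R in 5.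

Step 3
Reactants: 5 methyl (4R,5S,6R)-4,5,6-trihydroxy-2-methylideneoct-7-enoate
Product: 6 methyl (3R,4S,5R)-3,4,5-trihydroxycyclohex-1-ene-1-carboxylate (methyl shikimate)
Conditions: second-generation Hoveyda–Grubbs catalyst RuCl2(H2IMes)(=CH-C6H4-2-OiPr) (5 mol %), 1,4-benzoquinone (10 mol %), degassed EtOAc (0.01 M), 60 °C
Reagents that add atoms: none
Why: The ruthenium benzylidene should exchange first with the unhindered monosubstituted C7=C8 vinyl group of 5, and the resulting alkylidene adds across the 1,1-disubstituted acrylate alkene in a [2+2] cycloaddition to a ruthenacyclobutane that cycloreverts with loss of ethene, which creates the trisubstituted, ester-conjugated C1=C2 bond of the ring. The closest known reaction type is ring-closing metathesis of a vinyl carbinol with an α-substituted acrylate to a cyclohex-1-ene-1-carboxylate. The single six-membered carbocycle is closed by this alkene metathesis, both new alkene carbons becoming ring members, and escape of ethene makes the closure irreversible. No stereocentre is formed, and C3, C4 and C5 are carried over unchanged because no bond to them is made or broken. The step needs ring closure to win over cross-metathesis oligomerisation and over ruthenium hydride isomerisation of the allylic alcohol; high dilution, the phosphine-free catalyst and 1,4-benzoquinone as hydride trap serve these needs, and initiation at the vinyl group rather than at the electron-poor acrylate means that the acrylate is met only intramolecularly.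

Step 4
Reactants: 6 methyl shikimate
Product: 7 methyl 3,4-O-(1-methoxyethylidene)shikimate (cyclic orthoacetate on O3 and O4, 5-OH free, both epimers at the orthoester carbon)
Conditions: MeC(OMe)3, CSA (cat.), MeCN, rt; then Et3N
Reagents that add atoms: trimethyl orthoacetate, COC(C)(OC)OC
Why: Acid-catalysed orthoester exchange, in which only the cis 3,4-diol can close an unstrained five-membered ring on the cyclohexene half-chair, so the trans 5-hydroxyl should stay free; the new orthoester carbon is formed as both epimers, which is of no consequence because it ends as the acetate carbonyl.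

Step 5
Reactants: 7 methyl 3,4-O-(1-methoxyethylidene)shikimate; 8 (R)-2-methylbutanoic acid
Product: 11 methyl (3R,4S,5R)-3-acetoxy-4-hydroxy-5-{[(2R)-2-methylbutanoyl]oxy}cyclohex-1-ene-1-carboxylate, via mixed anhydride 9 (not isolated), via acylated orthoester 10 (not isolated)
Conditions: 8, 2,4,6-Cl3C6H2COCl, Et3N, THF, rt; then 7, DMAP, toluene, rt; then AcOH/H2O 4:1, rt
Reagents that add atoms: water, O
Why: Yamaguchi esterification through mixed anhydride 9 acylates the only free hydroxyl under basic conditions that spare the orthoester and the α-stereocentre of 8, and mild aqueous acid then opens the orthoester of 10 by way of the dioxolan-2-ylium ion, whose hemiorthoester should collapse under stereoelectronic control to leave the acetate on the pseudoaxial O3 and the free hydroxyl on the equatorial O4 (axial-ester rule for cis-fused cyclic orthoesters), all stereocentres being retained.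

Step 6
Reactants: 11 methyl (3R,4S,5R)-3-acetoxy-4-hydroxy-5-{[(2R)-2-methylbutanoyl]oxy}cyclohex-1-ene-1-carboxylate
Product: 12 methyl (3R,4S,5R)-3-acetoxy-5-{[(2R)-2-methylbutanoyl]oxy}-4-(propanoyloxy)cyclohex-1-ene-1-carboxylate (the target)
Conditions: (EtCO)2O, pyridine, DMAP (cat.), CH2Cl2, 0 °C
Reagents that add atoms: propanoic anhydride, CCC(=O)OC(=O)CC
Why: DMAP-catalysed acylation of the one remaining hydroxyl is fast at 0 °C and should outrun acetyl migration from O3, so each ester stays on the oxygen assigned to it.

Compound list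
1 | methyl β-D-ribofuranoside | CO[C@@H]1O[C@H](CO)[C@@H](O)[C@H]1O | starting material
2 | methyl 5-deoxy-5-iodo-β-D-ribofuranoside | CO[C@@H]1O[C@H](CI)[C@@H](O)[C@H]1O | intermediate
3 | methyl 2-(bromomethyl)acrylate | C=C(CBr)C(=O)OC | starting material
4 | (2R,3R)-2,3-dihydroxypent-4-enal | O=C[C@H](O)[C@H](O)C=C | intermediate
5 | methyl (4R,5S,6R)-4,5,6-trihydroxy-2-methylideneoct-7-enoate | C=C[C@@H](O)[C@@H](O)[C@H](O)CC(=C)C(=O)OC | intermediate
6 | methyl (3R,4S,5R)-3,4,5-trihydroxycyclohex-1-ene-1-carboxylate (methyl shikimate) | O[C@@H]1[C@H](O)C=C(C(=O)OC)C[C@H]1O | intermediate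
7 | methyl 3,4-O-(1-methoxyethylidene)shikimate (both epimers at the orthoester carbon) | CC2(OC)O[C@@H]1[C@H](O2)C=C(C(=O)OC)C[C@H]1O | intermediate
8 | (R)-2-methylbutanoic acid | CC[C@@H](C)C(=O)O | starting material
9 | (R)-2-methylbutanoic 2,4,6-trichlorobenzoic anhydride | CC[C@@H](C)C(=O)OC(=O)c1c(Cl)cc(Cl)cc1Cl | intermediate
10 | methyl 3,4-O-(1-methoxyethylidene)-5-O-[(2R)-2-methylbutanoyl]shikimate (both epimers at the orthoester carbon) | CC2(OC)O[C@@H]1[C@H](O2)C=C(C(=O)OC)C[C@H]1OC(=O)[C@H](C)CC | intermediate
11 | methyl (3R,4S,5R)-3-acetoxy-4-hydroxy-5-{[(2R)-2-methylbutanoyl]oxy}cyclohex-1-ene-1-carboxylate | O[C@@H]1[C@H](OC(C)=O)C=C(C(=O)OC)C[C@H]1OC(=O)[C@H](C)CC | intermediate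
12 | methyl (3R,4S,5R)-3-acetoxy-5-{[(2R)-2-methylbutanoyl]oxy}-4-(propanoyloxy)cyclohex-1-ene-1-carboxylate | CCC(=O)O[C@@H]1[C@H](OC(C)=O)C=C(C(=O)OC)C[C@H]1OC(=O)[C@H](C)CC | target

Total step count: 6. Longest linear sequence: 6 steps (1 to 2 to 5 to 6 to 7 to 11 to 12).

Steps most likely to fail

Step 2. Chelation control may erode in the addition to the unprotected aldehyde, so that both faces are attacked; the hydroxy ester may also begin to lactonise. The fallback sets out from 2 and comes back at 6; it sets the carbinol centre by inversion instead of by the addition. Compound 2 is converted with 2,2-dimethoxypropane and CSA into methyl 5-deoxy-5-iodo-2,3-O-isopropylidene-β-D-ribofuranoside F1. Zinc in THF/H2O under ultrasound with 3 then fragments it to (4R,5R)-5-ethenyl-2,2-dimethyl-1,3-dioxolane-4-carbaldehyde F2 (not isolated), which is allylated in the same flask. The dioxolane cannot chelate, so polar non-chelation control should favour the erythro alcohol methyl (4S)-4-hydroxy-2-methylidene-4-(5-ethenyl-2,2-dimethyl-1,3-dioxolan-4-yl)butanoate F3. A Mitsunobu reaction (4-nitrobenzoic acid, PPh3, DIAD, toluene) inverts the carbinol to the 4-nitrobenzoate F4. Ring-closing metathesis under the conditions of step 3 should give methyl 3,4-O-isopropylidene-5-O-(4-nitrobenzoyl)shikimate F5. AcOH/H2O at 50 °C removes the acetonide to give methyl 5-O-(4-nitrobenzoyl)shikimate F6, and K2CO3 in MeOH at 0 °C releases 6.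

Step 5. The hemiorthoester may collapse unselectively, or the acetyl group may migrate from O3 to O4 before step 6. The fallback sets out from 11, including material that carries the acetyl group on O4, and comes back at 12; it replaces orthoester opening by catalyst-directed acylation of the free cis-diol. Acid-catalysed methanolysis (AcCl cat., MeOH, 0 °C) should remove the acetate faster than the α-branched ester and give the diol methyl 5-O-[(2R)-2-methylbutanoyl]shikimate F7. Borinic-acid-catalysed acylation (EtCOCl, iPr2NEt, 2-aminoethyl diphenylborinate 10 mol %, MeCN, rt) targets the equatorial oxygen of a cis-diol and should give methyl 5-O-[(2R)-2-methylbutanoyl]-4-O-propanoylshikimate F8. Ac2O, pyridine and DMAP then acetylate O3 to give 12.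

Step 3. The catalyst may decompose to a ruthenium hydride at the free allylic alcohol, with double-bond migration, or the diene may oligomerise by cross-metathesis. The fallback sets out from 5 and comes back at 6; it moves the ring closure onto a fully esterified substrate. Peracetylation (Ac2O, pyridine, DMAP) gives methyl (4R,5S,6R)-4,5,6-triacetoxy-2-methylideneoct-7-enoate F9. Ring-closing metathesis with the second-generation Grubbs catalyst RuCl2(H2IMes)(PCy3)(=CHPh) in toluene at 80 °C should give methyl 3,4,5-tri-O-acetylshikimate F10. Zemplén transesterification (NaOMe cat., MeOH, 0 °C) returns 6.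

Further compounds
F1 | step 2 | methyl 5-deoxy-5-iodo-2,3-O-isopropylidene-β-D-ribofuranoside | CO[C@@H]1O[C@H](CI)[C@H]2OC(C)(C)O[C@@H]12
F2 | step 2 | (4R,5R)-5-ethenyl-2,2-dimethyl-1,3-dioxolane-4-carbaldehyde | O=C[C@@H]1OC(C)(C)O[C@@H]1C=C
F3 | step 2 | methyl (4S)-4-hydroxy-2-methylidene-4-(5-ethenyl-2,2-dimethyl-1,3-dioxolan-4-yl)butanoate, erythro adduct | C=C[C@H]1OC(C)(C)O[C@H]1[C@@H](O)CC(=C)C(=O)OC
F4 | step 2 | methyl (4R)-2-methylidene-4-(4-nitrobenzoyloxy)-4-(5-ethenyl-2,2-dimethyl-1,3-dioxolan-4-yl)butanoate | C=C[C@H]1OC(C)(C)O[C@H]1[C@H](OC(=O)c1ccc(cc1)[N+](=O)[O-])CC(=C)C(=O)OC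
F5 | step 2 | methyl 3,4-O-isopropylidene-5-O-(4-nitrobenzoyl)shikimate | CC2(C)O[C@@H]1[C@H](O2)C=C(C(=O)OC)C[C@H]1OC(=O)c1ccc(cc1)[N+](=O)[O-]
F6 | step 2 | methyl 5-O-(4-nitrobenzoyl)shikimate | O[C@@H]1[C@H](O)C=C(C(=O)OC)C[C@H]1OC(=O)c1ccc(cc1)[N+](=O)[O-]
F7 | step 5 | methyl 5-O-[(2R)-2-methylbutanoyl]shikimate | O[C@@H]1[C@H](O)C=C(C(=O)OC)C[C@H]1OC(=O)[C@H](C)CC
F8 | step 5 | methyl 5-O-[(2R)-2-methylbutanoyl]-4-O-propanoylshikimate | CCC(=O)O[C@@H]1[C@H](O)C=C(C(=O)OC)C[C@H]1OC(=O)[C@H](C)CC
F9 | step 3 | methyl (4R,5S,6R)-4,5,6-triacetoxy-2-methylideneoct-7-enoate | C=C[C@@H](OC(C)=O)[C@@H](OC(C)=O)[C@H](OC(C)=O)CC(=C)C(=O)OC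
F10 | step 3 | methyl 3,4,5-tri-O-acetylshikimate | CC(=O)O[C@@H]1[C@H](OC(C)=O)C=C(C(=O)OC)C[C@H]1OC(C)=O
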